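## Retrosynthetic overview

1. Acid ⇐ methyl ester ⇐ side-chain C–C bond between a ring B CH2CH2–borane (from a vinyl group) and methyl but-2-ynoate; syn addition fixes the E alkene.
2. Ring A: carbonyl removal (Wolff–Kishner) ⇐ reductive alkylation of a ring A enone with 5-bromo-2-methylpent-2-ene, which sets the ring-fusion H and the C(Me)(alkyl) centre.
3. Ring B vinyl ⇐ alkenyl nonaflate ⇐ one-carbon ring expansion of a cyclopentanone by a C(Me)(SiMe3) diazo unit (1,2-shift, then silyl shift to one regiodefined enol derivative).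
4. Bicyclic enedione ⇐ amino-acid-mediated asymmetric Robinson annulation of 2-methylcyclopentane-1,3-dione with ethyl vinyl ketone, which sets the angular methyl centre.
5. Ring order: purchased five-membered ring → ring A (annulation) → ring B grown from five to six members.

Assumption: (trimethylsilyl)diazomethane (hexane solution), potassium ethenyltrifluoroborate, 5-bromo-2-methylpent-2-ene and methyl but-2-ynoate are bought; ring A is the ring with the C(Me)(4-methylpent-3-enyl) centre, ring B the ring with the tetrasubstituted alkene.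

## Route

Step 1
Reactants: 1 2-methylcyclopentane-1,3-dione; 2 pent-1-en-3-one (ethyl vinyl ketone)
Product: 4 (7aS)-4,7a-dimethyl-2,3,7,7a-tetrahydro-1H-indene-1,5(6H)-dione, via Michael triketone 3 (not isolated)
Conditions: 2 (1.5 equiv), H2O, 23 °C; concentrate; then L-phenylalanine (1.0 equiv, recovered), 1 M HClO4 (0.5 equiv), MeCN, 80 °C; recrystallise
Reagents that add atoms: none
Why: Michael addition followed by amino-acid-mediated enamine aldol condensation (Hajos–Parrish/Eder–Sauer–Wiechert Robinson annulation), in which the L-amino acid enamine selects one of the two enantiotopic ring carbonyls and sets the quaternary centre as S.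

Step 2
Reactants: 5 (trimethylsilyl)diazomethane; 6 iodomethane
Product: 8 1-diazo-1-(trimethylsilyl)ethane, via lithiated diazoalkane 7 (not isolated)
Conditions: n-BuLi (1.05 equiv), THF, −78 °C; then 6 (1.1 equiv), −78 → 0 °C; used as a titrated solution
Reagents that add atoms: none
Why: C-lithiation of the silyl diazoalkane and SN2 methylation, a known preparation of this disubstituted diazo reagent.

Step 3
Reactants: 4 (7aS)-4,7a-dimethyl-2,3,7,7a-tetrahydro-1H-indene-1,5(6H)-dione; 8 1-diazo-1-(trimethylsilyl)ethane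
Product: 11 (8aS)-2,5,8a-trimethyl-6-oxo-3,4,6,7,8,8a-hexahydronaphthalen-1-yl nonafluorobutane-1-sulfonate, via α-silyl ketone 9 (not isolated), via silyl enol ether 10 (not isolated)
Conditions: 8 (1.5 equiv), Sc(OTf)3 (5 mol %), toluene, −78 → 23 °C; then THF, NfF (2.0 equiv), Bu4NF (0.3 equiv), 0 → 23 °C
Reagents that add atoms: nonafluorobutane-1-sulfonyl fluoride (NfF), FS(=O)(=O)C(F)(F)C(F)(F)C(F)(F)C(F)(F)F
Why: Proposed new method: Sc(OTf)3 activates the non-conjugated cyclopentanone carbonyl (more electrophilic than the enone) for attack by the diazo carbon of 8, loss of N2 drives a 1,2-shift of the ring CH2 rather than the quaternary carbon to give the six-membered α-silyl ketone 9, a 1,3-Brook (C-to-O silyl) shift then gives the single tetrasubstituted enol silane 10, and catalytic fluoride releases that regiodefined enolate for O-sulfonylation by NfF without any base that could enolise the enone; the closest known reaction types are the Sc(OTf)3-catalysed Tiffeneau–Demjanov-type ring expansion of cycloalkanones with Me3SiCHN2 ending in Brook rearrangement, and fluoride-catalysed nonaflation of silyl enol ethers, while the fully substituted silyl diazoalkane on an α-quaternary cyclopentanone, the selection over an enone and the one-flask sequence are new.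

Step 4
Reactants: 11 (8aS)-2,5,8a-trimethyl-6-oxo-3,4,6,7,8,8a-hexahydronaphthalen-1-yl nonafluorobutane-1-sulfonate; 12 potassium ethenyltrifluoroborate
Product: 13 (4aS)-5-ethenyl-1,4a,6-trimethyl-4,4a,7,8-tetrahydronaphthalen-2(3H)-one
Conditions: PdCl2(dppf) (5 mol %), Cs2CO3 (3 equiv), THF/H2O 9:1, 70 °C
Reagents that add atoms: none
Why: Suzuki–Miyaura cross-coupling of an alkenyl sulfonate with a vinyltrifluoroborate, which tolerates the enone and couples readily even at a tetrasubstituted alkenyl carbon next to a quaternary centre.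

Step 5
Reactants: 13 (4aS)-5-ethenyl-1,4a,6-trimethyl-4,4a,7,8-tetrahydronaphthalen-2(3H)-one; 14 5-bromo-2-methylpent-2-ene
Product: 16 (1S,4aS,8aR)-5-ethenyl-1,4a,6-trimethyl-1-(4-methylpent-3-en-1-yl)-3,4,4a,7,8,8a-hexahydronaphthalen-2(1H)-one, via lithium enolate 15 (not isolated)
Conditions: Li (2.1 equiv, titrated to first persistent blue), t-BuOH (1.0 equiv), NH3/THF, −78 °C; evaporate NH3; then 14 (4 equiv), HMPA/THF, −40 → 23 °C; H2O
Reagents that add atoms: none
Why: Stork reductive alkylation (Birch reduction of the enone, then enolate alkylation), in which axial protonation at the β-carbon gives the trans-decalin with the ring-fusion H anti to the angular methyl, and the regiospecific enolate is alkylated on the face opposite the angular methyl so the new chain ends trans to it; the twisted tetra-alkyl diene is reduced much more slowly than the enone when lithium is titrated.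

Step 6
Reactants: 16 (1S,4aS,8aR)-5-ethenyl-1,4a,6-trimethyl-1-(4-methylpent-3-en-1-yl)-3,4,4a,7,8,8a-hexahydronaphthalen-2(1H)-one
Product: 18 (4aS,5S,8aS)-1-ethenyl-2,5,8a-trimethyl-5-(4-methylpent-3-en-1-yl)-3,4,4a,5,6,7,8,8a-octahydronaphthalene, via hydrazone 17 (not isolated)
Conditions: N2H4·H2O, KOH, diethylene glycol, degassed, 130 → 210 °C
Reagents that add atoms: none
Why: Wolff–Kishner reduction (Huang–Minlon conditions) removes the ring A carbonyl; no stereocentre is enolisable, so none is scrambled.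

Step 7
Reactants: 18 (4aS,5S,8aS)-1-ethenyl-2,5,8a-trimethyl-5-(4-methylpent-3-en-1-yl)-3,4,4a,5,6,7,8,8a-octahydronaphthalene; 19 methyl but-2-ynoate
Product: 21 methyl (2E)-3-methyl-5-[(4aS,5S,8aS)-2,5,8a-trimethyl-5-(4-methylpent-3-en-1-yl)-3,4,4a,5,6,7,8,8a-octahydronaphthalen-1-yl]pent-2-enoate, via alkylborane 20 (not isolated)
Conditions: 9-BBN (1.2 equiv), THF, 0 → 23 °C; then 19 (1.5 equiv), CuOAc (10 mol %), P(OPh)3 (20 mol %), t-BuOK (10 mol %), t-BuOH (1.2 equiv), 1,4-dioxane, 40 °C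
Reagents that add atoms: none
Why: 9-BBN hydroborates only the monosubstituted alkene (anti-Markovnikov), and copper-catalysed conjugate addition of the B-alkyl group to the ynoate (syn carbocupration, then protonation with retention) places the chain trans to the ester, giving the E alkene.

Step 8
Reactants: 21 methyl (2E)-3-methyl-5-[(4aS,5S,8aS)-2,5,8a-trimethyl-5-(4-methylpent-3-en-1-yl)-3,4,4a,5,6,7,8,8a-octahydronaphthalen-1-yl]pent-2-enoate
Product: 22 (2E)-3-methyl-5-[(4aS,5S,8aS)-2,5,8a-trimethyl-5-(4-methylpent-3-en-1-yl)-3,4,4a,5,6,7,8,8a-octahydronaphthalen-1-yl]pent-2-enoic acid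
Conditions: LiOH (5 equiv), THF/MeOH/H2O, 50 °C; then 1 M HCl
Reagents that add atoms: lithium hydroxide, [Li+].[OH-]
Why: Ester saponification; the β,β-disubstituted enoate keeps its E geometry under these mild conditions.

## Compound list

1 | 2-methylcyclopentane-1,3-dione | CC1C(=O)CCC1=O | starting material
2 | pent-1-en-3-one (ethyl vinyl ketone) | CCC(=O)C=C | starting material
3 | 2-methyl-2-(3-oxopentyl)cyclopentane-1,3-dione | CCC(=O)CCC1(C)C(=O)CCC1=O | intermediate
4 | (7aS)-4,7a-dimethyl-2,3,7,7a-tetrahydro-1H-indene-1,5(6H)-dione | O=C1CC[C@]2(C)C(=O)CCC2=C1C | intermediate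
5 | (trimethylsilyl)diazomethane | C[Si](C)(C)C=[N+]=[N-] | starting material
6 | iodomethane | CI | starting material
7 | lithio(trimethylsilyl)diazomethane | [Li]C(=[N+]=[N-])[Si](C)(C)C | intermediate
8 | 1-diazo-1-(trimethylsilyl)ethane | CC(=[N+]=[N-])[Si](C)(C)C | intermediate
9 | (8aS)-2,5,8a-trimethyl-2-(trimethylsilyl)-3,4,8,8a-tetrahydronaphthalene-1,6(2H,7H)-dione (both C2 epimers) | O=C1CC[C@]2(C)C(=O)C(C)([Si](C)(C)C)CCC2=C1C | intermediate
10 | (4aS)-1,4a,6-trimethyl-5-[(trimethylsilyl)oxy]-4,4a,7,8-tetrahydronaphthalen-2(3H)-one | O=C1CC[C@]2(C)C(O[Si](C)(C)C)=C(C)CCC2=C1C | intermediate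
11 | (8aS)-2,5,8a-trimethyl-6-oxo-3,4,6,7,8,8a-hexahydronaphthalen-1-yl nonafluorobutane-1-sulfonate | O=C1CC[C@]2(C)C(OS(=O)(=O)C(F)(F)C(F)(F)C(F)(F)C(F)(F)F)=C(C)CCC2=C1C | intermediate
12 | potassium ethenyltrifluoroborate | C=C[B-](F)(F)F.[K+] | starting material
13 | (4aS)-5-ethenyl-1,4a,6-trimethyl-4,4a,7,8-tetrahydronaphthalen-2(3H)-one | O=C1CC[C@]2(C)C(C=C)=C(C)CCC2=C1C | intermediate
14 | 5-bromo-2-methylpent-2-ene | CC(C)=CCCBr | starting material
15 | lithium (4aS,8aR)-5-ethenyl-1,4a,6-trimethyl-3,4,4a,7,8,8a-hexahydronaphthalen-2-olate | CC1=C(O[Li])CC[C@]2(C)C(C=C)=C(C)CC[C@@H]12 | intermediate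
16 | (1S,4aS,8aR)-5-ethenyl-1,4a,6-trimethyl-1-(4-methylpent-3-en-1-yl)-3,4,4a,7,8,8a-hexahydronaphthalen-2(1H)-one | CC(C)=CCC[C@]1(C)C(=O)CC[C@]2(C)C(C=C)=C(C)CC[C@@H]12 | intermediate
17 | (1S,4aS,8aR)-5-ethenyl-1,4a,6-trimethyl-1-(4-methylpent-3-en-1-yl)-3,4,4a,7,8,8a-hexahydronaphthalen-2(1H)-one hydrazone | CC(C)=CCC[C@]1(C)C(=NN)CC[C@]2(C)C(C=C)=C(C)CC[C@@H]12 | intermediate
18 | (4aS,5S,8aS)-1-ethenyl-2,5,8a-trimethyl-5-(4-methylpent-3-en-1-yl)-3,4,4a,5,6,7,8,8a-octahydronaphthalene | CC(C)=CCC[C@]1(C)CCC[C@]2(C)C(C=C)=C(C)CC[C@@H]12 | intermediate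
19 | methyl but-2-ynoate | CC#CC(=O)OC | starting material
20 | 9-{2-[(4aS,5S,8aS)-2,5,8a-trimethyl-5-(4-methylpent-3-en-1-yl)-3,4,4a,5,6,7,8,8a-octahydronaphthalen-1-yl]ethyl}-9-borabicyclo[3.3.1]nonane | CC(C)=CCC[C@]1(C)CCC[C@]2(C)C(CCB3C4CCCC3CCC4)=C(C)CC[C@@H]12 | intermediate
21 | methyl (2E)-3-methyl-5-[(4aS,5S,8aS)-2,5,8a-trimethyl-5-(4-methylpent-3-en-1-yl)-3,4,4a,5,6,7,8,8a-octahydronaphthalen-1-yl]pent-2-enoate | CC(C)=CCC[C@]1(C)CCC[C@]2(C)C(CC/C(C)=C/C(=O)OC)=C(C)CC[C@@H]12 | intermediate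
22 | (2E)-3-methyl-5-[(4aS,5S,8aS)-2,5,8a-trimethyl-5-(4-methylpent-3-en-1-yl)-3,4,4a,5,6,7,8,8a-octahydronaphthalen-1-yl]pent-2-enoic acid | CC(C)=CCC[C@]1(C)CCC[C@]2(C)C(CC/C(C)=C/C(=O)O)=C(C)CC[C@@H]12 | target

## Step count and risks

Total steps: 8. Longest linear sequence: 7 (steps 1, 3, 4, 5, 6, 7, 8); step 2 is a one-step side branch that makes the diazo reagent.

Most likely to fail:

**Step 3 (the proposed new step).** The α-quaternary cyclopentanone may be too hindered for the disubstituted silyl diazoalkane, the enone may compete, or the free enolate may exchange a proton with the enone before it is sulfonylated.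

**Step 5.** The conjugated diene may be partly reduced, and the unactivated bromide alkylates a hindered enolate slowly. The fallback sets out from 11 and comes back at 21, carrying an isolated alkene in place of the diene. Negishi coupling of 11 (PdCl2(dppf), THF, 60 °C) with but-3-en-1-ylzinc chloride F1 (from bought but-3-enylmagnesium bromide and ZnCl2) gives (4aR)-5-(but-3-en-1-yl)-1,4a,6-trimethyl-4,4a,7,8-tetrahydronaphthalen-2(3H)-one F2. Li/NH3 reductive alkylation with 14 gives (1S,4aS,8aR)-5-(but-3-en-1-yl)-1,4a,6-trimethyl-1-(4-methylpent-3-en-1-yl)-3,4,4a,7,8,8a-hexahydronaphthalen-2(1H)-one F3, and Wolff–Kishner reduction gives (4aS,5S,8aS)-1-(but-3-en-1-yl)-2,5,8a-trimethyl-5-(4-methylpent-3-en-1-yl)-3,4,4a,5,6,7,8,8a-octahydronaphthalene F4. Wacker oxidation of the terminal alkene (PdCl2, CuCl, O2, DMF/H2O) gives 4-[(4aS,5S,8aS)-2,5,8a-trimethyl-5-(4-methylpent-3-en-1-yl)-3,4,4a,5,6,7,8,8a-octahydronaphthalen-1-yl]butan-2-one F5. Horner–Wadsworth–Emmons olefination (trimethyl phosphonoacetate, NaH, THF) gives 21 after removal of the minor Z isomer.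

**Step 7.** The hindered homoallylic borane may transfer poorly to copper. The fallback sets out from 18 and comes back at 21. 18 is hydroborated to 20 as before, and 20 is then joined by B-alkyl Suzuki–Miyaura coupling (PdCl2(dppf), K3PO4, DMF/H2O, 50 °C) with methyl (2E)-3-{[(trifluoromethyl)sulfonyl]oxy}but-2-enoate F6 (from methyl acetoacetate, Tf2O and aqueous Me4NOH). Coupling proceeds with retention of alkene geometry and gives 21.

## Further compounds

F1 | step 5 | but-3-en-1-ylzinc chloride | C=CCC[Zn]Cl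
F2 | step 5 | (4aR)-5-(but-3-en-1-yl)-1,4a,6-trimethyl-4,4a,7,8-tetrahydronaphthalen-2(3H)-one | O=C1CC[C@]2(C)C(CCC=C)=C(C)CCC2=C1C
F3 | step 5 | (1S,4aS,8aR)-5-(but-3-en-1-yl)-1,4a,6-trimethyl-1-(4-methylpent-3-en-1-yl)-3,4,4a,7,8,8a-hexahydronaphthalen-2(1H)-one | CC(C)=CCC[C@]1(C)C(=O)CC[C@]2(C)C(CCC=C)=C(C)CC[C@@H]12
F4 | step 5 | (4aS,5S,8aS)-1-(but-3-en-1-yl)-2,5,8a-trimethyl-5-(4-methylpent-3-en-1-yl)-3,4,4a,5,6,7,8,8a-octahydronaphthalene | CC(C)=CCC[C@]1(C)CCC[C@]2(C)C(CCC=C)=C(C)CC[C@@H]12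
F5 | step 5 | 4-[(4aS,5S,8aS)-2,5,8a-trimethyl-5-(4-methylpent-3-en-1-yl)-3,4,4a,5,6,7,8,8a-octahydronaphthalen-1-yl]butan-2-one | CC(C)=CCC[C@]1(C)CCC[C@]2(C)C(CCC(C)=O)=C(C)CC[C@@H]12
F6 | step 7 | methyl (2E)-3-{[(trifluoromethyl)sulfonyl]oxy}but-2-enoate | COC(=O)/C=C(\C)OS(=O)(=O)C(F)(F)F
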